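The C2-symmetric C40 tetrol is cut at both C11=C12 bonds into a C10 dialdehyde and two C15 halves; each half rests on one disconnection. The feature used lies in ring atoms C4–C6 (carotenoid numbering): the C4 carbinol is the allylic partner of the fully substituted C5=C6 double bond whose C6 end holds alkyne carbon C7. Moving that oxygen across the allyl unit to C6 uncovers a tertiary alkynyl alcohol beside a C4=C5 alkene, the acetylide adduct of a C3-silyloxy enone from ketoisophorone. Pyridinium chlorochromate C5H5NH[CrO3Cl] performs this in reverse in one operation, giving the C4 ketone and C5=C6 alkene while erasing the uncontrolled C6 centre.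

Key step: step 4

Remarks on the chemistry:
- Positions in the target are given in carotenoid numbering (ring C1–C6, chain from C7); compound names carry their own locants.
- Only the C3 oxygen of each ring comes from ketoisophorone; the C4 oxygen is delivered by chromium in step 4, and the carbinol oxygen of the precursor leaves with the reduced metal.
- The precursor keeps an O–TBS/C–TMS pair so that one buffered fluoride treatment frees the directing hydroxyl and the alkyne together; no cerium additive is planned because the ketone that receives the acetylide has no α-hydrogen.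
- Assumption: the sense of induction in step 1 follows the aryl ketone model of the Ru/TsDPEN catalyst, with the enone π-system in the aryl position; if it were reversed, the (R,R) catalyst would be used.
- Assumption: (2E,4E,6E)-2,7-dimethylocta-2,4,6-trienedial is a purchasable carotenoid building block.

Step 1
Reactants: 1 ketoisophorone (2,6,6-trimethylcyclohex-2-ene-1,4-dione)
Product: 2 (4S)-4-hydroxy-2,6,6-trimethylcyclohex-2-en-1-one
Conditions: RuCl[(S,S)-TsDPEN](p-cymene) (1 mol %), KOH (2 mol %), i-PrOH, 23 °C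
Reagents that add atoms: none
Why: Noyori asymmetric transfer hydrogenation, in which the bifunctional Ru–H/N–H transfer should choose the open C4 carbonyl (flanked by CH2 and CH=) over the C1 carbonyl shielded by the quaternary carbon and the vinylic methyl, and the (S,S) ligand should set 4S, the later C3 of each ring.

Step 2
Reactants: 2 (4S)-4-hydroxy-2,6,6-trimethylcyclohex-2-en-1-one
Product: 3 (4S)-4-[(tert-butyldimethylsilyl)oxy]-2,6,6-trimethylcyclohex-2-en-1-one
Conditions: TBSCl, imidazole, DMF, 23 °C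
Reagents that add atoms: tert-butyldimethylsilyl chloride, CC(C)(C)[Si](C)(C)Cl
Why: Standard silylation of an unhindered secondary alcohol, which removes the acidic hydrogen before step 3 and keeps this oxygen out of reach of chromium in step 4.

Step 3
Reactants: 3 (4S)-4-[(tert-butyldimethylsilyl)oxy]-2,6,6-trimethylcyclohex-2-en-1-one; 4 trimethylsilylacetylene
Product: 6 (4S)-4-[(tert-butyldimethylsilyl)oxy]-2,6,6-trimethyl-1-[(trimethylsilyl)ethynyl]cyclohex-2-en-1-ol as both C1 epimers, via lithium (trimethylsilyl)acetylide 5 (not isolated)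
Conditions: 4, n-BuLi, THF, −78 °C; then 3, −78 to −20 °C
Reagents that add atoms: none
Why: Carbonyl 1,2-addition of a lithium acetylide to a ketone without α-hydrogen, so the small linear nucleophile should add between the gem-dimethyl carbon and the vinylic methyl without enolisation, and the epimer mixture is accepted because step 4 destroys that centre.

Step 4
Reactants: 6 (4S)-4-[(tert-butyldimethylsilyl)oxy]-2,6,6-trimethyl-1-[(trimethylsilyl)ethynyl]cyclohex-2-en-1-ol (both C1 epimers)
Product: 9 (6S)-6-[(tert-butyldimethylsilyl)oxy]-2,4,4-trimethyl-3-[(trimethylsilyl)ethynyl]cyclohex-2-en-1-one, via tertiary chlorochromate ester 7 (not isolated), via transposed secondary chlorochromate ester 8 (not isolated)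
Conditions: C5H5NH[CrO3Cl] (3 equiv), 4 Å molecular sieves, CH2Cl2, 23 °C
Reagents that add atoms: pyridinium chlorochromate, [O-][Cr](=O)(=O)Cl.c1cc[nH+]cc1 (supplies the ketone oxygen)
Why: Hexavalent chromium esterifies the tertiary hydroxyl of either epimer (7); a [3,3] shift of this chromate, or the equivalent tight allyl cation/chromate pair, then bonds a chromium-bound oxygen to the alkene CH carbon and moves the double bond to the ring carbon that bears the alkyne (8), where it is tetrasubstituted and enyne-conjugated. Only 8 carries a carbinol hydrogen, so its collapse to the ketone is the sole, irreversible exit and pulls the equilibrium forward; the ketone oxygen is therefore one supplied by the oxidant, while the original carbinol oxygen departs on the reduced metal. The closest known reaction type is the Dauben–Michno (Babler) oxidative 1,3-transposition of tertiary allylic alcohols, which is established for 1-alkynylcyclohex-2-en-1-ols. No ring is closed and no stereocentre is created; the carbinol centre is destroyed, so the two epimers of 6 converge on one enone. The step needs site selectivity and an untouched silyloxy stereocentre: the other oxygen is capped as a TBS ether, a shift onto the alkyne would have to pass through an allenyl chromate, and the silyloxy carbon is an sp3 bystander that the acidic, non-enolising medium should leave alone.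

Step 5
Reactants: 9 (6S)-6-[(tert-butyldimethylsilyl)oxy]-2,4,4-trimethyl-3-[(trimethylsilyl)ethynyl]cyclohex-2-en-1-one
Product: 10 (6S)-3-ethynyl-6-hydroxy-2,4,4-trimethylcyclohex-2-en-1-one
Conditions: Bu4NF, AcOH (1:1), THF, 0 °C
Reagents that add atoms: none
Why: Fluoride-induced desilylation cleaves the O–Si and the C(sp)–Si bond in one operation, and the acetic acid buffer protonates alkoxide and acetylide at once so that the α-ketol should not enolise toward its stereocentre.

Step 6
Reactants: 10 (6S)-3-ethynyl-6-hydroxy-2,4,4-trimethylcyclohex-2-en-1-one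
Product: 12 (1S,2S)-4-ethynyl-3,5,5-trimethylcyclohex-3-ene-1,2-diol, via tetramethylammonium alkoxydiacetoxyhydridoborate 11 (not isolated)
Conditions: Me4NBH(OAc)3, MeCN/AcOH, −30 to 0 °C
Reagents that add atoms: none
Why: Evans–Saksena hydroxyl-directed reduction, in which boron exchanges onto the C3 oxygen (11) and passes hydride to C4 on the face of the C3–O bond, so H-4 is cis and the new hydroxyl trans to the directing oxygen (4S, C2 of 12), the free reagent being too weak to reduce the enone unaided.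

Step 7
Reactants: 12 (1S,2S)-4-ethynyl-3,5,5-trimethylcyclohex-3-ene-1,2-diol
Product: 13 (1S,2S)-1,2-bis[(tert-butyldimethylsilyl)oxy]-4-ethynyl-3,5,5-trimethylcyclohex-3-ene
Conditions: TBSOTf, 2,6-lutidine, CH2Cl2, −78 to 0 °C
Reagents that add atoms: tert-butyldimethylsilyl trifluoromethanesulfonate, CC(C)(C)[Si](C)(C)OS(=O)(=O)C(F)(F)F
Why: Silylation with a silyl triflate and a hindered pyridine base should cap both the allylic and the neighbouring secondary hydroxyl without ionising the acid-labile allylic position.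

Step 8
Reactants: 13 (1S,2S)-1,2-bis[(tert-butyldimethylsilyl)oxy]-4-ethynyl-3,5,5-trimethylcyclohex-3-ene; 14 ethyl but-2-ynoate
Product: 15 ethyl (2E)-5-{(3S,4S)-3,4-bis[(tert-butyldimethylsilyl)oxy]-2,6,6-trimethylcyclohex-1-en-1-yl}-3-methylpent-2-en-4-ynoate
Conditions: Pd(OAc)2 (3 mol %), tris(2,6-dimethoxyphenyl)phosphine (3 mol %), THF, 23 °C
Reagents that add atoms: none
Why: Trost alkyne–alkynoate cross-addition, in which the alkynylpalladium adds syn across the ynoate with the alkynyl group at the β-carbon and protonolysis keeps that geometry, which should give the 2E enynoate and so the E C9=C10 bond.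

Step 9
Reactants: 15 ethyl (2E)-5-{(3S,4S)-3,4-bis[(tert-butyldimethylsilyl)oxy]-2,6,6-trimethylcyclohex-1-en-1-yl}-3-methylpent-2-en-4-ynoate
Product: 16 (2E)-5-{(3S,4S)-3,4-bis[(tert-butyldimethylsilyl)oxy]-2,6,6-trimethylcyclohex-1-en-1-yl}-3-methylpent-2-en-4-yn-1-ol
Conditions: i-Bu2AlH, CH2Cl2, −78 °C; aq. KNaC4H4O6 (tartrate) work-up
Reagents that add atoms: none
Why: 1,2-Reduction of a conjugated ester by an aluminium hydride at low temperature should give the allylic alcohol and leave the enyne, the silyl ethers and the alkene geometry alone.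

Step 10
Reactants: 16 (2E)-5-{(3S,4S)-3,4-bis[(tert-butyldimethylsilyl)oxy]-2,6,6-trimethylcyclohex-1-en-1-yl}-3-methylpent-2-en-4-yn-1-ol
Product: 18 tributyl[(2E)-5-{(3S,4S)-3,4-bis[(tert-butyldimethylsilyl)oxy]-2,6,6-trimethylcyclohex-1-en-1-yl}-3-methylpent-2-en-4-yn-1-yl]phosphonium bromide, via allylic bromide 17 (not isolated)
Conditions: CBr4, PBu3 (1 equiv), CH2Cl2, −20 °C; then PBu3 (1 equiv), 23 °C
Reagents that add atoms: carbon tetrabromide, BrC(Br)(Br)Br; tributylphosphine, CCCCP(CCCC)CCCC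
Why: Appel bromination of the primary allylic alcohol followed by SN2 quaternisation of bromide 17 with a second equivalent of the same phosphine, both under neutral conditions that should spare the allylic silyl ether and the enyne geometry.

Step 11
Reactants: 18 tributyl[(2E)-5-{(3S,4S)-3,4-bis[(tert-butyldimethylsilyl)oxy]-2,6,6-trimethylcyclohex-1-en-1-yl}-3-methylpent-2-en-4-yn-1-yl]phosphonium bromide (2 equiv); 19 (2E,4E,6E)-2,7-dimethylocta-2,4,6-trienedial
Product: 22 (3S,4S,3'S,4'S)-3,4,3',4'-tetrakis[(tert-butyldimethylsilyl)oxy]-7,8,7',8'-tetradehydro-β,β-carotene (all-E), via tributylphosphonium ylide 20 (not isolated), via C25 monoolefination aldehyde 21 (not isolated)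
Conditions: NaOMe, MeOH/CH2Cl2, 23 °C, dark
Reagents that add atoms: none
Why: Twofold Wittig olefination with an allylic trialkylphosphonium ylide, a class that gives E-alkenes with aldehydes (hence tributyl in place of triphenyl), so both new C11=C12 bonds should be E while the three E bonds of 19 and the C9=C10 bond are carried through.

Step 12
Reactants: 22 (3S,4S,3'S,4'S)-3,4,3',4'-tetrakis[(tert-butyldimethylsilyl)oxy]-7,8,7',8'-tetradehydro-β,β-carotene
Product: 23 (3S,4S,3'S,4'S)-7,8,7',8'-tetradehydro-β,β-carotene-3,4,3',4'-tetrol (all-E), CNP0283832.1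
Conditions: Bu4NF, THF, 23 °C, dark
Reagents that add atoms: none
Why: Fluoride-induced cleavage of the four secondary silyl ethers in a non-acidic medium should free the tetrol without ionising the allylic C4 and C4' hydroxyls.

Compound list
1 | ketoisophorone (2,6,6-trimethylcyclohex-2-ene-1,4-dione) | CC1=CC(=O)CC(C)(C)C1=O | starting material
2 | (4S)-4-hydroxy-2,6,6-trimethylcyclohex-2-en-1-one | CC1=C[C@@H](O)CC(C)(C)C1=O | intermediate
3 | (4S)-4-[(tert-butyldimethylsilyl)oxy]-2,6,6-trimethylcyclohex-2-en-1-one | CC1=C[C@@H](O[Si](C)(C)C(C)(C)C)CC(C)(C)C1=O | intermediate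
4 | trimethylsilylacetylene | C#C[Si](C)(C)C | starting material
5 | lithium (trimethylsilyl)acetylide (not isolated) | [Li]C#C[Si](C)(C)C | intermediate
6 | (4S)-4-[(tert-butyldimethylsilyl)oxy]-2,6,6-trimethyl-1-[(trimethylsilyl)ethynyl]cyclohex-2-en-1-ol (both C1 epimers) | CC1=C[C@@H](O[Si](C)(C)C(C)(C)C)CC(C)(C)C1(O)C#C[Si](C)(C)C | intermediate
7 | tertiary chlorochromate ester of 6 (not isolated) | CC1=C[C@@H](O[Si](C)(C)C(C)(C)C)CC(C)(C)C1(O[Cr](=O)(=O)Cl)C#C[Si](C)(C)C | intermediate
8 | transposed secondary chlorochromate ester (not isolated) | CC1=C(C#C[Si](C)(C)C)C(C)(C)C[C@H](O[Si](C)(C)C(C)(C)C)C1O[Cr](=O)(=O)Cl | intermediate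
9 | (6S)-6-[(tert-butyldimethylsilyl)oxy]-2,4,4-trimethyl-3-[(trimethylsilyl)ethynyl]cyclohex-2-en-1-one | CC1=C(C#C[Si](C)(C)C)C(C)(C)C[C@H](O[Si](C)(C)C(C)(C)C)C1=O | intermediate
10 | (6S)-3-ethynyl-6-hydroxy-2,4,4-trimethylcyclohex-2-en-1-one | CC1=C(C#C)C(C)(C)C[C@H](O)C1=O | intermediate
11 | tetramethylammonium alkoxydiacetoxyhydridoborate of 10 (not isolated) | CC1=C(C#C)C(C)(C)C[C@H](O[BH-](OC(C)=O)OC(C)=O)C1=O.C[N+](C)(C)C | intermediate
12 | (1S,2S)-4-ethynyl-3,5,5-trimethylcyclohex-3-ene-1,2-diol (trans) | CC1=C(C#C)C(C)(C)C[C@H](O)[C@H]1O | intermediate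
13 | (1S,2S)-1,2-bis[(tert-butyldimethylsilyl)oxy]-4-ethynyl-3,5,5-trimethylcyclohex-3-ene | CC1=C(C#C)C(C)(C)C[C@H](O[Si](C)(C)C(C)(C)C)[C@H]1O[Si](C)(C)C(C)(C)C | intermediate
14 | ethyl but-2-ynoate | CC#CC(=O)OCC | starting material
15 | ethyl (2E)-5-{(3S,4S)-3,4-bis[(tert-butyldimethylsilyl)oxy]-2,6,6-trimethylcyclohex-1-en-1-yl}-3-methylpent-2-en-4-ynoate | CC1=C(C#C/C(C)=C/C(=O)OCC)C(C)(C)C[C@H](O[Si](C)(C)C(C)(C)C)[C@H]1O[Si](C)(C)C(C)(C)C | intermediate
16 | (2E)-5-{(3S,4S)-3,4-bis[(tert-butyldimethylsilyl)oxy]-2,6,6-trimethylcyclohex-1-en-1-yl}-3-methylpent-2-en-4-yn-1-ol | CC1=C(C#C/C(C)=C/CO)C(C)(C)C[C@H](O[Si](C)(C)C(C)(C)C)[C@H]1O[Si](C)(C)C(C)(C)C | intermediate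
17 | (3S,4S)-1-[(3E)-5-bromo-3-methylpent-3-en-1-yn-1-yl]-3,4-bis[(tert-butyldimethylsilyl)oxy]-2,6,6-trimethylcyclohex-1-ene (not isolated) | CC1=C(C#C/C(C)=C/CBr)C(C)(C)C[C@H](O[Si](C)(C)C(C)(C)C)[C@H]1O[Si](C)(C)C(C)(C)C | intermediate
18 | tributyl[(2E)-5-{(3S,4S)-3,4-bis[(tert-butyldimethylsilyl)oxy]-2,6,6-trimethylcyclohex-1-en-1-yl}-3-methylpent-2-en-4-yn-1-yl]phosphonium bromide | CC1=C(C#C/C(C)=C/C[P+](CCCC)(CCCC)CCCC)C(C)(C)C[C@H](O[Si](C)(C)C(C)(C)C)[C@H]1O[Si](C)(C)C(C)(C)C.[Br-] | intermediate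
19 | (2E,4E,6E)-2,7-dimethylocta-2,4,6-trienedial | O=C/C(C)=C/C=C/C=C(\C)C=O | starting material
20 | tributylphosphonium ylide of 18 (not isolated) | CC1=C(C#C/C(C)=C/C=P(CCCC)(CCCC)CCCC)C(C)(C)C[C@H](O[Si](C)(C)C(C)(C)C)[C@H]1O[Si](C)(C)C(C)(C)C | intermediate
21 | (2E,4E,6E,8E,10E)-13-{(3S,4S)-3,4-bis[(tert-butyldimethylsilyl)oxy]-2,6,6-trimethylcyclohex-1-en-1-yl}-2,7,11-trimethyltrideca-2,4,6,8,10-pentaen-12-ynal (not isolated) | CC1=C(C#C/C(C)=C/C=C/C(C)=C/C=C/C=C(\C)C=O)C(C)(C)C[C@H](O[Si](C)(C)C(C)(C)C)[C@H]1O[Si](C)(C)C(C)(C)C | intermediate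
22 | (3S,4S,3'S,4'S)-3,4,3',4'-tetrakis[(tert-butyldimethylsilyl)oxy]-7,8,7',8'-tetradehydro-β,β-carotene (all-E) | CC1=C(C#C/C(C)=C/C=C/C(C)=C/C=C/C=C(C)/C=C/C=C(\C)C#CC2=C(C)[C@H](O[Si](C)(C)C(C)(C)C)[C@@H](O[Si](C)(C)C(C)(C)C)CC2(C)C)C(C)(C)C[C@H](O[Si](C)(C)C(C)(C)C)[C@H]1O[Si](C)(C)C(C)(C)C | intermediate
23 | (3S,4S,3'S,4'S)-7,8,7',8'-tetradehydro-β,β-carotene-3,4,3',4'-tetrol (all-E) | CC1=C(C#C/C(C)=C/C=C/C(C)=C/C=C/C=C(C)/C=C/C=C(\C)C#CC2=C(C)[C@H](O)[C@@H](O)CC2(C)C)C(C)(C)C[C@H](O)[C@H]1O | target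

Total step count: 12
Longest linear sequence: 12 steps (1 to 23); 4, 14 and 19 enter as purchased materials.

Steps most likely to fail

1. Step 4. The crowded tertiary chromate may ionise and then lose a proton or pick up chloride instead of recombining at the alkene terminus, or the shift may stall before oxidation. Fallback, setting out from 6 and returning at 9: the hydroxyl would first be moved without oxidation by rhenium-oxo catalysis (Ph3SiOReO3, Et2O, −50 to 0 °C), the equilibrium favouring the secondary, enyne-conjugated alcohol (6S)-6-[(tert-butyldimethylsilyl)oxy]-2,4,4-trimethyl-3-[(trimethylsilyl)ethynyl]cyclohex-2-en-1-ol F1 (both C1 epimers). This would then be oxidised with Dess–Martin periodinane (NaHCO3, CH2Cl2) to 9.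

2. Step 6. Facial control may be lost if hydride is transferred before boron has exchanged onto the C3 oxygen, and the acetic acid medium may ionise the newly formed allylic alcohol. Fallback, setting out from 9 and returning at 13: reduction of the silyl ether 9 with Li[BH(s-Bu)3] (THF, −78 °C), whose bulk should favour equatorial attack and give the cis alcohol (1R,6S)-6-[(tert-butyldimethylsilyl)oxy]-2,4,4-trimethyl-3-[(trimethylsilyl)ethynyl]cyclohex-2-en-1-ol F2. Mitsunobu inversion (4-nitrobenzoic acid, PPh3, DIAD, toluene) would give the trans ester (1S,6S)-6-[(tert-butyldimethylsilyl)oxy]-2,4,4-trimethyl-3-[(trimethylsilyl)ethynyl]cyclohex-2-en-1-yl 4-nitrobenzoate F3. K2CO3 in MeOH would remove the ester and the alkynyl silane to give (1S,6S)-6-[(tert-butyldimethylsilyl)oxy]-3-ethynyl-2,4,4-trimethylcyclohex-2-en-1-ol F4, and silylation (TBSOTf, 2,6-lutidine) would lead to 13.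

3. Step 11. The two olefinations may proceed with partial Z selectivity, and the C9=C10 bond may scramble by rotation in the delocalised allylic ylide. Fallback, setting out from 16 and returning at 22, with every double bond fixed by a stereospecific step: MnO2 (CH2Cl2) would give the enynal (2E)-5-{(3S,4S)-3,4-bis[(tert-butyldimethylsilyl)oxy]-2,6,6-trimethylcyclohex-1-en-1-yl}-3-methylpent-2-en-4-ynal F5. Takai–Utimoto boryl olefination (CrCl2, Cl2CHBpin, LiI, THF) would give the boronate 2-[(1E,3E)-6-{(3S,4S)-3,4-bis[(tert-butyldimethylsilyl)oxy]-2,6,6-trimethylcyclohex-1-en-1-yl}-4-methylhexa-1,3-dien-5-yn-1-yl]-4,4,5,5-tetramethyl-1,3,2-dioxaborolane F6. Separately, Sonogashira coupling of (E)-1,2-dichloroethene with propyne (Pd(PPh3)4, CuI, n-BuNH2) would give (E)-oct-4-ene-2,6-diyne F7. Hydrozirconation with Cp2Zr(H)Cl, in which zirconium should settle on the methyl-bearing carbons, followed by I2 would give (2E,4E,6E)-2,7-diiodoocta-2,4,6-triene F8. Twofold Suzuki–Miyaura coupling of F6 with F8 (Pd(PPh3)4, aqueous K3PO4, THF) would give 22.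

Further compounds
F1 | step 4 | (6S)-6-[(tert-butyldimethylsilyl)oxy]-2,4,4-trimethyl-3-[(trimethylsilyl)ethynyl]cyclohex-2-en-1-ol (both C1 epimers) | CC1=C(C#C[Si](C)(C)C)C(C)(C)C[C@H](O[Si](C)(C)C(C)(C)C)C1O
F2 | step 6 | (1R,6S)-6-[(tert-butyldimethylsilyl)oxy]-2,4,4-trimethyl-3-[(trimethylsilyl)ethynyl]cyclohex-2-en-1-ol | CC1=C(C#C[Si](C)(C)C)C(C)(C)C[C@H](O[Si](C)(C)C(C)(C)C)[C@@H]1O
F3 | step 6 | (1S,6S)-6-[(tert-butyldimethylsilyl)oxy]-2,4,4-trimethyl-3-[(trimethylsilyl)ethynyl]cyclohex-2-en-1-yl 4-nitrobenzoate | CC1=C(C#C[Si](C)(C)C)C(C)(C)C[C@H](O[Si](C)(C)C(C)(C)C)[C@H]1OC(=O)c1ccc(cc1)[N+](=O)[O-]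
F4 | step 6 | (1S,6S)-6-[(tert-butyldimethylsilyl)oxy]-3-ethynyl-2,4,4-trimethylcyclohex-2-en-1-ol | CC1=C(C#C)C(C)(C)C[C@H](O[Si](C)(C)C(C)(C)C)[C@H]1O
F5 | step 11 | (2E)-5-{(3S,4S)-3,4-bis[(tert-butyldimethylsilyl)oxy]-2,6,6-trimethylcyclohex-1-en-1-yl}-3-methylpent-2-en-4-ynal | CC1=C(C#C/C(C)=C/C=O)C(C)(C)C[C@H](O[Si](C)(C)C(C)(C)C)[C@H]1O[Si](C)(C)C(C)(C)C
F6 | step 11 | 2-[(1E,3E)-6-{(3S,4S)-3,4-bis[(tert-butyldimethylsilyl)oxy]-2,6,6-trimethylcyclohex-1-en-1-yl}-4-methylhexa-1,3-dien-5-yn-1-yl]-4,4,5,5-tetramethyl-1,3,2-dioxaborolane | CC1=C(C#C/C(C)=C/C=C/B2OC(C)(C)C(C)(C)O2)C(C)(C)C[C@H](O[Si](C)(C)C(C)(C)C)[C@H]1O[Si](C)(C)C(C)(C)C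
F7 | step 11 | (E)-oct-4-ene-2,6-diyne | CC#C/C=C/C#CC
F8 | step 11 | (2E,4E,6E)-2,7-diiodoocta-2,4,6-triene | I/C(C)=C/C=C/C=C(C)/I
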